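**Plan**

The chain is numbered from C1 (the CH2 on furan ring A) through C2 (the acetoxy carbon) to C11 (the CH2 on furan ring B). The retrosynthesis cuts the C6=C7 alkene first (cross-metathesis), then the acetate C–O bond, then C2–C3 and C4–CH3 in one operation.
The enabling feature is that the C2 carbinol, the C3=C4 alkene and the C4 methyl group lying cis to C2 form the pattern left by syn addition of an aldehyde carbon and a methyl group across a terminal C3≡C4 alkyne. Ring A with C1–C2 therefore comes from 3-furylacetaldehyde, C3–C6 from pent-1-en-4-yne and the methyl from Me2Zn, merged on zerovalent nickel.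
Forward, alcohol oxidation, the three-component coupling and acetylation give the C1–C6 acetate with a terminal alkene. Ring B with C7–C11 is built separately as a 3-methyl-1,3-diene by Kumada coupling, cross-metathesis with methacrolein and Wittig methylenation. A last cross-metathesis joins the halves at C6=C7; both furans are bought and no ring is formed.
Stereochemistry: (S) at C2 comes from the chiral phosphoramidite on nickel, 3E from the cis placement of nickel and C2 in the metallacycle, 8E from the methacrolein metathesis and 6E from the final metathesis.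

Key step: step 2

Assumption: the facial preference of the phosphoramidite cannot be predicted for this alkyl alkyne and arylacetaldehyde pair, so the ligand antipode that gives the (S)-carbinol would be fixed in the first experiments by Mosher ester analysis of 7.

**Route**

Step 1
Reactants: 1 2-(furan-3-yl)ethanol
Product: 2 2-(furan-3-yl)acetaldehyde
Conditions: Dess–Martin periodinane (1.2 equiv), CH2Cl2, 0 °C to rt; pentane, short silica pad, cold concentration, used at once
Reagents that add atoms: none
Why: Dess–Martin oxidation stops cleanly at the aldehyde under non-aqueous, nearly neutral conditions, which suits an enolisable arylacetaldehyde that is passed on without storage.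

Step 2
Reactants: 2 2-(furan-3-yl)acetaldehyde; 3 pent-1-en-4-yne; 4 dimethylzinc
Product: 7 (2S,3E)-1-(furan-3-yl)-4-methylhepta-3,6-dien-2-ol, via oxanickelacyclopentene 5 (not isolated), via methylzinc alkoxide 6 (not isolated)
Conditions: Ni(cod)2 (10 mol%), SIPHOS-PE-type spirobiindane phosphoramidite (12 mol%), Me2Zn (2.5 equiv), toluene, 0 °C, 2 and 3 (1.5 equiv) added over 4 h; then sat. aq. NH4Cl
Reagents that add atoms: pent-1-en-4-yne 3, C#CCC=C; dimethylzinc 4, C[Zn]C
Why: Proposed new method: zerovalent nickel carrying one phosphoramidite binds 2 and 3 and couples them oxidatively to metallacycle 5, with the aldehyde carbon bonded to the CH terminus of the alkyne (C3) and nickel on C4; Me2Zn then transfers methyl to divalent nickel and zinc to oxygen, and C4–CH3 reductive elimination with retention gives alkoxide 6 and returns zerovalent nickel. The closest known reaction type is the nickel-catalysed three-component alkylative coupling of alkynes, aldehydes and organozincs, whose enantioselective phosphoramidite variant is established for aryl-substituted alkynes with non-enolisable aldehydes but not for a terminal alkyl alkyne with an enolisable arylacetaldehyde. No ring of the target is closed: the only ring formed is the transient five-membered oxanickelacycle, made by oxidative cyclisation on nickel and opened again by the methyl transfer. The one new stereocentre, C2, is set in the oxidative cyclisation, where the chiral phosphoramidite distinguishes the two faces of the nickel-bound aldehyde, and the 3E geometry follows because nickel and C2 are cis in 5 and methyl takes the place of nickel. The step needs regioselectivity, supplied by the steric difference between the hydrogen-bearing and the allyl-bearing alkyne carbons, and chemoselectivity over alkyne oligomerisation, direct methyl addition and aldol condensation, which slow addition of 2 and 3 into excess weakly basic Me2Zn at 0 °C should provide.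

Step 3
Reactants: 7 (2S,3E)-1-(furan-3-yl)-4-methylhepta-3,6-dien-2-ol
Product: 8 (2S,3E)-1-(furan-3-yl)-4-methylhepta-3,6-dien-2-yl acetate
Conditions: Ac2O, pyridine, DMAP (cat.), CH2Cl2, 0 °C to rt
Reagents that add atoms: acetic anhydride, CC(=O)OC(C)=O
Why: DMAP-catalysed acylation of a secondary alcohol takes place at oxygen only, so the (S) configuration at C2 is carried through unchanged.

Step 4
Reactants: 9 3-bromofuran; 10 but-3-en-1-ylmagnesium bromide
Product: 11 3-(but-3-en-1-yl)furan
Conditions: Ni(dppp)Cl2 (3 mol%), THF, 0 °C to reflux; aq. NH4Cl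
Reagents that add atoms: but-3-en-1-ylmagnesium bromide 10, C=CCC[Mg]Br
Why: Kumada–Corriu coupling of a heteroaryl bromide with a primary alkyl Grignard reagent is a standard entry to 3-alkylfurans, the chelating diphosphine on nickel holding back β-hydride elimination.

Step 5
Reactants: 11 3-(but-3-en-1-yl)furan; 12 methacrolein
Product: 13 (2E)-5-(furan-3-yl)-2-methylpent-2-enal
Conditions: second-generation Hoveyda–Grubbs catalyst, RuCl2(SIMes)(=CH-C6H4-2-OiPr) (5 mol%), methacrolein (5 equiv), CH2Cl2, 40 °C
Reagents that add atoms: methacrolein 12, CC(=C)C=O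
Why: Olefin cross-metathesis of a terminal alkene with excess methacrolein is a well-used route to 2-methyl-2-enals and should strongly favour the E isomer on thermodynamic grounds, the furan being inert to the ruthenium carbene.

Step 6
Reactants: 13 (2E)-5-(furan-3-yl)-2-methylpent-2-enal
Product: 14 3-[(3E)-4-methylhexa-3,5-dien-1-yl]furan
Conditions: Ph3PCH3Br, KOtBu, THF, 0 °C to rt
Reagents that add atoms: methyltriphenylphosphonium bromide, C[P+](c1ccccc1)(c1ccccc1)c1ccccc1.[Br-]
Why: Wittig methylenation of an α,β-unsaturated aldehyde with the unstabilised ylide gives the terminal diene without touching the existing trisubstituted E alkene.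

Step 7
Reactants: 8 (2S,3E)-1-(furan-3-yl)-4-methylhepta-3,6-dien-2-yl acetate; 14 3-[(3E)-4-methylhexa-3,5-dien-1-yl]furan
Product: 15 (2S,3E,6E,8E)-1,11-di(furan-3-yl)-4,8-dimethylundeca-3,6,8-trien-2-yl acetate
Conditions: second-generation Hoveyda–Grubbs catalyst (2 × 5 mol%), 14 (3 equiv), 1,4-benzoquinone (10 mol%), CH2Cl2, 40 °C
Reagents that add atoms: diene 14, C=C/C(C)=C/CCc1ccoc1
Why: Olefin cross-metathesis between a terminal alkene and a 1,3-diene whose second double bond is trisubstituted is known to engage only the unhindered vinyl group and to favour the E-configured conjugated product, while benzoquinone should suppress ruthenium hydride migration in the skipped diene and C2 is not involved.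

**Compound list**

1 | 2-(furan-3-yl)ethanol | OCCc1ccoc1 | starting material
2 | 2-(furan-3-yl)acetaldehyde | O=CCc1ccoc1 | intermediate
3 | pent-1-en-4-yne | C#CCC=C | starting material
4 | dimethylzinc | C[Zn]C | starting material
5 | oxanickelacyclopentene, (3S)-3-(furan-3-ylmethyl)-5-(prop-2-en-1-yl)-2-oxa-1-nickelacyclopent-4-ene (phosphoramidite on nickel not drawn) | C=CCC1=C[C@H](Cc2ccoc2)O[Ni]1 | intermediate
6 | methylzinc alkoxide, methylzinc (2S,3E)-1-(furan-3-yl)-4-methylhepta-3,6-dien-2-olate | C[Zn]O[C@H](/C=C(\C)CC=C)Cc1ccoc1 | intermediate
7 | (2S,3E)-1-(furan-3-yl)-4-methylhepta-3,6-dien-2-ol | O[C@H](/C=C(\C)CC=C)Cc1ccoc1 | intermediate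
8 | (2S,3E)-1-(furan-3-yl)-4-methylhepta-3,6-dien-2-yl acetate | CC(=O)O[C@H](/C=C(\C)CC=C)Cc1ccoc1 | intermediate
9 | 3-bromofuran | Brc1ccoc1 | starting material
10 | but-3-en-1-ylmagnesium bromide | C=CCC[Mg]Br | starting material
11 | 3-(but-3-en-1-yl)furan | C=CCCc1ccoc1 | intermediate
12 | methacrolein (2-methylprop-2-enal) | CC(=C)C=O | starting material
13 | (2E)-5-(furan-3-yl)-2-methylpent-2-enal | O=C/C(C)=C/CCc1ccoc1 | intermediate
14 | 3-[(3E)-4-methylhexa-3,5-dien-1-yl]furan | C=C/C(C)=C/CCc1ccoc1 | intermediate
15 | (2S,3E,6E,8E)-1,11-di(furan-3-yl)-4,8-dimethylundeca-3,6,8-trien-2-yl acetate | CC(=O)O[C@H](/C=C(\C)C/C=C/C(C)=C/CCc1ccoc1)Cc1ccoc1 | target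

**Count**

Total steps: 7. Longest linear sequence: 4 steps (steps 1, 2, 3 and 7 from 1; equally steps 4, 5, 6 and 7 from 9).

**Steps most likely to fail**

Step 2. The terminal alkyne may oligomerise or insert twice on nickel, the arylacetaldehyde may enolise and condense or take up methyl directly, and facial discrimination by the ligand may be weak for this untested substrate pair. The fallback uses known chemistry, sets out from alkyne 3 and aldehyde 2 and comes back at 7. Zirconium-catalysed carboalumination of 3 (Me3Al, Cp2ZrCl2, CH2Cl2) followed by I2 gives (1E)-1-iodo-2-methylpenta-1,4-diene F1, with methyl and iodine cis. Nozaki–Hiyama–Kishi coupling of this iodide with 2 (CrCl2, cat. NiCl2, DMF) gives racemic (3E)-1-(furan-3-yl)-4-methylhepta-3,6-dien-2-ol F2. MnO2 in CH2Cl2 oxidises it to (3E)-1-(furan-3-yl)-4-methylhepta-3,6-dien-2-one F3. Corey–Bakshi–Shibata reduction with the (R)-methyl oxazaborolidine and catecholborane in toluene at −78 °C, the alkenyl group acting as the large substituent, should then give 7.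

Step 7. The carbene may rest as the conjugated vinylcarbene derived from 14 and turn over slowly, metathesis may give an E/Z mixture at C6=C7, the skipped alkene may migrate into conjugation, and homodimerisation of 8 would consume material. The fallback forms the C7–C8 bond by cross-coupling instead; it sets out from alcohol 7 and 3-bromofuran 9 and comes back at 15. Cross-metathesis of 7 with vinylboronic acid pinacol ester (second-generation Hoveyda–Grubbs catalyst) gives (2S,3E,6E)-1-(furan-3-yl)-4-methyl-7-(4,4,5,5-tetramethyl-1,3,2-dioxaborolan-2-yl)hepta-3,6-dien-2-ol F4. Kumada coupling of 9 with pent-3-yn-1-ylmagnesium bromide (Ni(dppp)Cl2) gives 3-(pent-3-yn-1-yl)furan F5. Hydrozirconation with excess Cp2Zr(H)Cl, equilibrated so that zirconium sits on the methyl-bearing carbon, and then I2 give 3-[(3E)-4-iodopent-3-en-1-yl]furan F6. Suzuki–Miyaura coupling of the boronate with the iodide (Pd(dppf)Cl2, K3PO4, THF/H2O) gives (2S,3E,6E,8E)-1,11-di(furan-3-yl)-4,8-dimethylundeca-3,6,8-trien-2-ol F7, and acetylation as in step 3 gives 15. The coupling is placed before acetylation so that zerovalent palladium never meets the allylic acetate.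

Step 5. Turnover with the electron-poor 1,1-disubstituted partner may be low, homodimerisation of 11 may dominate, and the catalyst may decompose before conversion is complete. The fallback replaces metathesis by carbonyl olefination; it sets out from 11 and comes back at 13. Lemieux–Johnson cleavage of the terminal alkene (cat. OsO4, NaIO4, 2,6-lutidine, dioxane/H2O) gives 3-(furan-3-yl)propanal F8. Wittig reaction with the stabilised ylide 2-(triphenylphosphoranylidene)propanal in toluene at 90 °C should then give the E enal 13.

**Further compounds**

F1 | step 2 | (1E)-1-iodo-2-methylpenta-1,4-diene | I/C=C(\C)CC=C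
F2 | step 2 | racemic (3E)-1-(furan-3-yl)-4-methylhepta-3,6-dien-2-ol | OC(/C=C(\C)CC=C)Cc1ccoc1
F3 | step 2 | (3E)-1-(furan-3-yl)-4-methylhepta-3,6-dien-2-one | O=C(/C=C(\C)CC=C)Cc1ccoc1
F4 | step 7 | (2S,3E,6E)-1-(furan-3-yl)-4-methyl-7-(4,4,5,5-tetramethyl-1,3,2-dioxaborolan-2-yl)hepta-3,6-dien-2-ol | O[C@H](/C=C(\C)C/C=C/B1OC(C)(C)C(C)(C)O1)Cc1ccoc1
F5 | step 7 | 3-(pent-3-yn-1-yl)furan | CC#CCCc1ccoc1
F6 | step 7 | 3-[(3E)-4-iodopent-3-en-1-yl]furan | I/C(C)=C/CCc1ccoc1
F7 | step 7 | (2S,3E,6E,8E)-1,11-di(furan-3-yl)-4,8-dimethylundeca-3,6,8-trien-2-ol | O[C@H](/C=C(\C)C/C=C/C(C)=C/CCc1ccoc1)Cc1ccoc1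
F8 | step 5 | 3-(furan-3-yl)propanal | O=CCCc1ccoc1
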